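Retrosynthetic cuts, in order: C6–Cl (SN2 inversion of a 6-alcohol made by a singlet-oxygen ene reaction on a Δ5 olefin); C5=C6 (ring-closing metathesis, ten-membered ring B); C3–C4 (Nozaki–Hiyama–Kishi with methacrolein); C8–C17 (Reformatsky, lactone ring C); C7–C8 (allylboration); C11–C12 (ring A); C1–C10 ([3,3]).
Forward order: neryl D-malate → Claisen (C1–C10) → keto aldehyde → ring A (step 10) → vinyl iodide and enone → ring C → C4/C5 unit → ring B → chloride.
Enabling feature 1: in ring A the tertiary C11–O carbon sits next to the C12 ketone (an acyloin). In the open form both are carbonyl carbons of like polarity (C11 methyl ketone, C12 aldehyde), so carbene umpolung of C12 can join them.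
Enabling feature 2: O11 and C2 stand 1,3-cis on ring A. A C2 methyl ester on C1 therefore captures only the correct C11 epimer as a γ-lactone (C1–C2–O–C11–C10, a 6-oxabicyclo[3.2.1]octane), while the other epimer reverts by retro-benzoin. This helper is removed in steps 11 and 12, where C2 becomes the vinyl iodide carbon.
Stereochemistry: C9 from D-malic acid; C10 and C1 from the chelated dianion and the chair [3,3] on the Z-olefin; C11 relayed from C1 by the lactone trap; C7 from the isopinocampheyl allylborane; C8 and C17 from C7 in the Reformatsky closure; C4 from a chiral chromium complex; C6 from peripheral attack of singlet oxygen on ring B, then inversion.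

Key step: step 10

Remark: briarane numbering is used (C1 quaternary, C2=C3, C4 OAc, C5=C16, C6 Cl, C7 O, C8 OH, C9 OAc, C10, C11(C20) OAc, C12=O, C13=C14, C15 on C1, C17(C18), C19 lactone C=O), the target is (1S,2E,4S,6S,7R,8R,9R,10S,11S,17R), TBS = tert-butyldimethylsilyl, and centres that are erased later (side-chain glycol carbon, C2 lactol, C12 carbinol, CHBr) are carried as mixtures and drawn without configuration.

Step 1
Reactants: 1 (R)-2-(2,2-dimethyl-5-oxo-1,3-dioxolan-4-yl)acetic acid; 2 nerol
Product: 3 neryl 2-[(4R)-2,2-dimethyl-5-oxo-1,3-dioxolan-4-yl]acetate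
Conditions: EDC·HCl, DMAP (cat.), CH2Cl2, 0 → 23 °C
Reagents that add atoms: none
Why: Steglich-type carbodiimide esterification joins the free β-carboxyl group of 1 to the primary allylic alcohol under neutral conditions, so the Z-olefin, the dioxolanone and C9 (from D-malic acid) are untouched.

Step 2
Reactants: 3 neryl dioxolanone acetate
Product: 4 1-methyl 4-neryl (2R)-2-hydroxybutanedioate
Conditions: K2CO3 (10 mol %), MeOH, 0 °C
Reagents that add atoms: methanol, CO
Why: Base-catalysed transesterification, in which methoxide opens the activated dioxolanone carbonyl with loss of acetone much faster than it attacks the plain neryl ester, frees the C9 hydroxyl needed for the dianion.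

Step 3
Reactants: 4 1-methyl 4-neryl (R)-malate
Product: 5 (2S,3R)-2-[(3R)-3,7-dimethylocta-1,6-dien-3-yl]-3-hydroxy-4-methoxy-4-oxobutanoic acid
Conditions: LiN(i-Pr)2 (2.6 equiv), THF, −78 → 23 °C; 1 M HCl
Reagents that add atoms: none
Why: Dianionic ester-enolate Claisen rearrangement, in which the lithium alkoxide–enolate chelate fixes the enolate geometry (enolate O cis to C9) and shields one face as in the Fráter–Seebach alkylation of malates, so that C10 forms anti to O9, and the chair transition state on the Z-olefin (methyl equatorial, homoprenyl axial) sets the quaternary C1.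

Step 4
Reactants: 5 Claisen acid
Product: 7 (3S,4R)-3-[(3R)-3,7-dimethylocta-1,6-dien-3-yl]-4-hydroxyoxolan-2-one, via dihydroxy acid 6 (not isolated)
Conditions: LiBH4, THF, 0 → 23 °C; 1 M HCl
Reagents that add atoms: none
Why: Chemoselective borohydride reduction takes the α-hydroxy methyl ester to the C8 alcohol while the lithium carboxylate is inert, and acidification closes the γ-lactone (C8–O–C11), which differentiates the two carboxyl carbons without touching a stereocentre.

Step 5
Reactants: 7 hydroxy lactone
Product: 8 (3S,4R)-3-[(3R)-3,7-dimethylocta-1,6-dien-3-yl]-4,5-dihydroxypentan-2-one (in equilibrium with its cyclic hemiketal)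
Conditions: MeLi (2.2 equiv), THF, −78 °C; aq. NH4Cl
Reagents that add atoms: methyllithium, [Li]C
Why: Mono-addition of an organolithium to a lactone works because the first equivalent deprotonates O9–H, the second adds to C11, and the lactol alkoxide persists at −78 °C, so the methyl ketone (C11, C20) appears only on quench.

Step 6
Reactants: 8 dihydroxy ketone
Product: 9 bis-TBS ether of 8 (O8 and O9)
Conditions: TBSCl (3 equiv), imidazole, DMAP (cat.), DMF, 40 °C
Reagents that add atoms: tert-butyldimethylsilyl chloride, CC(C)(C)[Si](C)(C)Cl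
Why: Standard silylation traps the open hydroxy-ketone form and masks O8 and O9, so that later no hydroxyl group can compete with O11 for the C2 ester in step 10.

Step 7
Reactants: 9 bis-TBS ketone
Product: 10 side-chain glycol of 9 (diol from the trisubstituted olefin, carbinol epimers)
Conditions: OsO4 (2 mol %), NMO, acetone–H2O, 0 °C
Reagents that add atoms: N-methylmorpholine N-oxide, C[N+]1([O-])CCOCC1; water, O
Why: Upjohn dihydroxylation is chemoselective for the electron-rich trisubstituted olefin over the neopentyl-type vinyl group, and the new carbinol centre is lost again in step 9.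

Step 8
Reactants: 10 vinyl glycol
Product: 11 C2 methyl ester glycol (vinyl group replaced by CO2Me on C1)
Conditions: O3, NaOH (2.5 M in MeOH), CH2Cl2, −78 °C
Reagents that add atoms: ozone, [O-][O+]=O; methanol, CO
Why: Ozonolysis in methanolic NaOH cleaves the vinyl group and oxidises the hemiacetal of the resulting aldehyde in situ to the methyl ester, which places the acyl trap on C1, and at −78 °C the ketone, glycol and silyl ethers are not affected.

Step 9
Reactants: 11 ester glycol
Product: 12 keto aldehyde ester (C11 methyl ketone, C12 aldehyde, C2 methyl ester; C1, C9, C10 as in the target)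
Conditions: NaIO4, THF–pH 7 buffer, 0 → 23 °C
Reagents that add atoms: none
Why: Malaprade glycol cleavage under neutral conditions unmasks the C12 aldehyde without epimerising C10.

Step 10
Reactants: 12 keto aldehyde ester
Product: 14 keto lactone, 1,5-dimethyl-6-oxabicyclo[3.2.1]octane-4,7-dione carrying the (1R)-1,2-bis(TBSO)ethyl group on C8 anti to the lactone bridge, via ketol ester 13 (not isolated)
Conditions: 2-(pentafluorophenyl)-6,7-dihydro-5H-pyrrolo[2,1-c][1,2,4]triazol-2-ium tetrafluoroborate (20 mol %), Et3N (1 equiv), 4 Å molecular sieves, toluene, 60 °C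
Reagents that add atoms: none
Why: The triazolylidene adds to the unhindered C12 aldehyde and proton transfer gives the Breslow enaminol, an acyl anion equivalent that attacks the C11 methyl ketone and then expels the carbene to give ketol 13, whose O11 acylates itself on the C2 ester (the carbene also catalyses this transesterification) to give 14. The closest known reaction type is the carbene-catalysed intramolecular crossed aldehyde–ketone benzoin reaction that gives six-membered tertiary α-ketols, combined with the known carbene-mediated retro-benzoin of such ketols. Ring A closes 6-exo-trig (C12 onto the C11 carbonyl) and the temporary lactone closes 5-exo-trig (O11 onto the C2 carbonyl). The only new stereocentre, C11, is controlled by C1: lactonisation is geometrically possible only when O11 and the C2 ester are 1,3-diaxial on the same face of ring A, and since C–C bond formation is reversible the other C11 epimer should return to 12 and drain into 14. The step needs the aldehyde and not the ketone to become the nucleophile (only an aldehyde can form the enaminol), benzoin closure to win over aldol closure of the enolisable aldehyde (weak amine base, aprotic medium), and C10 to keep its configuration (its proton is tertiary and flanked by the quaternary C1). O8 and O9 are silylated and C8 is at the alcohol level, so the C2 ester is the only acyl acceptor within reach of O11.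

Step 11
Reactants: 14 keto lactone
Product: 15 bridged lactol carbinol (C2 lactol, C12 alcohol)
Conditions: i-Bu2AlH (3.5 equiv), CH2Cl2, −78 °C; aq. potassium sodium tartrate
Reagents that add atoms: none
Why: Hydride reduction with i-Bu2AlH stops at the lactol because the aluminium hemiacetal of the bridged lactone is stable at −78 °C, and the simultaneous reduction of C12 is harmless since both new centres are erased in steps 12 and 13.

Step 12
Reactants: 15 lactol carbinol
Product: 16 (E)-vinyl iodide diol (C2=C3–I on C1; free O11–H and O12–H)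
Conditions: CrCl2 (8 equiv), CHI3 (3 equiv), THF–dioxane, 0 → 23 °C
Reagents that add atoms: iodoform, IC(I)I
Why: Takai olefination acts on the hydroxy aldehyde that is in equilibrium with the lactol, the geminal dichromium reagent being aldehyde-selective, tolerant of free hydroxyl groups and E-selective, and this opens the temporary lactone ring and releases O11.

Step 13
Reactants: 16 vinyl iodide diol
Product: 18 α-hydroxy enone (C12 ketone, C13=C14, free O11–H), via saturated ketol 17 (not isolated)
Conditions: IBX (4 equiv), DMSO, 23 °C then 75 °C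
Reagents that add atoms: none
Why: IBX oxidation converts the secondary C12 alcohol of the glycol to the ketone without C–C cleavage, and IBX dehydrogenation at higher temperature then installs C13=C14 with unambiguous regiochemistry because C11 is fully substituted.

Step 14
Reactants: 18 α-hydroxy enone
Product: 19 11-acetate
Conditions: Ac2O, DMAP, Et3N, CH2Cl2, 40 °C
Reagents that add atoms: acetic anhydride, CC(=O)OC(C)=O
Why: DMAP-catalysed acylation esterifies the only free hydroxyl group, the tertiary O11–H, at a stage where the tertiary C8 alcohol of the target does not yet exist.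

Step 15
Reactants: 19 11-acetate
Product: 20 primary C8 alcohol (O9–TBS retained)
Conditions: HF·pyridine, pyridine, THF, 0 °C
Reagents that add atoms: none
Why: Selective desilylation removes the unhindered primary TBS ether much faster than the hindered secondary one at C9, and buffered fluoride leaves the acetate, enone and vinyl iodide intact.

Step 16
Reactants: 20 primary alcohol
Product: 21 C8 aldehyde
Conditions: Dess–Martin periodinane, CH2Cl2, 0 → 23 °C
Reagents that add atoms: none
Why: Dess–Martin oxidation gives the α-silyloxy aldehyde under non-basic conditions, so C9 does not epimerise.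

Step 17
Reactants: 21 C8 aldehyde
Product: 23 anti-7,8-diol with a C7 vinyl group (C7 as in the target), via bis-boron adduct 22 (not isolated)
Conditions: allenylboronic acid pinacol ester, (−)-Ipc2BH [from (+)-α-pinene], toluene, 0 then 85 °C; 21, −78 °C; NaBO3·4H2O, THF–H2O, 23 °C
Reagents that add atoms: allenylboronic acid pinacol ester, C=C=CB1OC(C)(C)C(C)(C)O1; sodium perborate, [Na+].[O-]OB=O
Why: Brown-type asymmetric allylboration with the (E)-γ-boryl allylborane through a closed chair transition state, followed by C–B oxidation with retention, gives the anti-diol, and the isopinocampheyl groups (reagent control) set C7 together with the transient C8 carbinol.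

Step 18
Reactants: 23 anti-diol
Product: 24 O7 2-bromopropanoate (CHBr epimers)
Conditions: 2-bromopropionyl bromide (1.05 equiv), 2,4,6-collidine, CH2Cl2, −78 °C
Reagents that add atoms: 2-bromopropionyl bromide, CC(Br)C(=O)Br
Why: Kinetically selective O-acylation works because the allylic O7–H is less hindered than O8–H, which is flanked by the C9 silyl ether, so the α-bromo ester should go on O7 only.

Step 19
Reactants: 24 bromopropanoate
Product: 25 α-acyloxy ketone (C8 ketone)
Conditions: Dess–Martin periodinane, CH2Cl2, 0 → 23 °C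
Reagents that add atoms: none
Why: Dess–Martin oxidation of the remaining secondary alcohol under neutral conditions avoids acyl migration and epimerisation or conjugation at the doubly activated C7.

Step 20
Reactants: 25 α-acyloxy ketone
Product: 26 β-hydroxy-γ-lactone (ring C; C7, C8, C17 as in the target; C7 vinyl)
Conditions: Zn dust (activated with TMSCl), THF, 0 → 23 °C; aq. NH4Cl
Reagents that add atoms: none
Why: Intramolecular Reformatsky reaction (5-exo-trig attack of the zinc enolate carbon C17 on the C8 ketone) builds the five-membered ring with the bulky C9 residue trans to the C7 vinyl group and the C17 methyl trans to C9, which sets C8 and C17, and neutral zinc spares the acetate, enone and vinyl iodide.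

Step 21
Reactants: 26 vinyl iodide lactone
Product: 27 (4S)-bis-allylic alcohol (C3–C4 bond made; isopropenyl group on C4)
Conditions: methacrolein (5 equiv), CrCl2 (4 equiv), NiCl2 (2 mol %), (S)-N-[2-(4-isopropyl-4,5-dihydrooxazol-2-yl)-6-methylphenyl]methanesulfonamide (4.4 equiv), Et3N, THF, 23 °C
Reagents that add atoms: methacrolein, CC(=C)C=O
Why: Nozaki–Hiyama–Kishi coupling adds the alkenylchromium species 1,2 to the aldehyde with retention of the E-olefin and tolerance of ketone, esters and free O8–H, and C4 is set by the chiral chromium–sulfonamide complex (reagent control) because the resident stereocentres are remote.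

Step 22
Reactants: 27 bis-allylic alcohol
Product: 28 4,8,9-triol
Conditions: HF·pyridine (excess), pyridine, THF, 23 °C
Reagents that add atoms: none
Why: Fluoride-mediated desilylation under buffered, non-basic conditions frees O9 without acetate migration from O11, retro-aldol of the β-hydroxy lactone or ionisation of the bis-allylic alcohol.

Step 23
Reactants: 28 triol
Product: 29 4,9,11-triacetate (free tertiary O8–H)
Conditions: Ac2O, pyridine, DMAP (cat.), CH2Cl2, 0 → 23 °C
Reagents that add atoms: acetic anhydride, CC(=O)OC(C)=O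
Why: Acylation under mild conditions esterifies the two secondary alcohols in one operation while the hindered tertiary O8–H remains free.

Step 24
Reactants: 29 triacetate diene
Product: 30 (2E,5Z)-macrocycle (ring B closed, C5(CH3)=C6)
Conditions: second-generation Hoveyda–Grubbs catalyst (20 mol %, slow addition), toluene (0.5 mM), 110 °C, argon sparge
Reagents that add atoms: none
Why: Ring-closing metathesis should start at the monosubstituted C6 vinyl group and close on the isopropenyl group, the trans-disposed arms on ring A and ring C holding the termini close, while the neopentyl C2=C3 olefin and the enone are inert, and ring strain favours the Z-trisubstituted olefin.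

Step 25
Reactants: 30 macrocycle
Product: 32 6-epi allylic alcohol (C5=C16 methylene, O6 on the outer face), via allylic hydroperoxide 31 (not isolated)
Conditions: O2, tetraphenylporphyrin (1 mol %), CH2Cl2, 0 °C, visible light (> 520 nm); then PPh3
Reagents that add atoms: dioxygen, O=O
Why: In the Schenck ene reaction singlet oxygen attacks only the trisubstituted olefin, from the outer face of ring B (turned away from C3 and C8), bonds to C6 and takes a hydrogen from the freely rotating C16 methyl because the C4 and C7 hydrogens lie in the olefin plane, which sets the C6–O bond and the exocyclic methylene, and long-wavelength light leaves the enone and 1,4-diene unexcited.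

Step 26
Reactants: 32 6-epi allylic alcohol
Product: 33 target
Conditions: PPh3, hexachloroacetone, CH2Cl2, −20 → 0 °C
Reagents that add atoms: hexachloroacetone, ClC(Cl)(Cl)C(=O)C(Cl)(Cl)Cl
Why: In this Appel-type chlorination chloride displaces the alkoxyphosphonium group by SN2 with inversion, which places Cl anti to O7 as in the target, this reagent pair being the one known to convert secondary allylic alcohols without allylic transposition, and the tertiary O8–H does not react.

Compound list
1 | (R)-2-(2,2-dimethyl-5-oxo-1,3-dioxolan-4-yl)acetic acid | OC(=O)C[C@H]1OC(C)(C)OC1=O | starting material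
2 | nerol, (Z)-3,7-dimethylocta-2,6-dien-1-ol | CC(C)=CCC/C(C)=C\CO | starting material
3 | neryl 2-[(4R)-2,2-dimethyl-5-oxo-1,3-dioxolan-4-yl]acetate | CC(C)=CCC/C(C)=C\COC(=O)C[C@H]1OC(C)(C)OC1=O | intermediate
4 | 1-methyl 4-neryl (2R)-2-hydroxybutanedioate | CC(C)=CCC/C(C)=C\COC(=O)C[C@@H](O)C(=O)OC | intermediate
5 | (2S,3R)-2-[(3R)-3,7-dimethylocta-1,6-dien-3-yl]-3-hydroxy-4-methoxy-4-oxobutanoic acid | C=C[C@@](C)(CCC=C(C)C)[C@H](C(=O)O)[C@@H](O)C(=O)OC | intermediate
6 | (2S,3R)-2-[(3R)-3,7-dimethylocta-1,6-dien-3-yl]-3,4-dihydroxybutanoic acid | C=C[C@@](C)(CCC=C(C)C)[C@H](C(=O)O)[C@@H](O)CO | intermediate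
7 | (3S,4R)-3-[(3R)-3,7-dimethylocta-1,6-dien-3-yl]-4-hydroxyoxolan-2-one | C=C[C@@](C)(CCC=C(C)C)[C@@H]1C(=O)OC[C@@H]1O | intermediate
8 | (3S,4R)-3-[(3R)-3,7-dimethylocta-1,6-dien-3-yl]-4,5-dihydroxypentan-2-one | C=C[C@@](C)(CCC=C(C)C)[C@H](C(C)=O)[C@@H](O)CO | intermediate
9 | bis-TBS ether of 8 | C=C[C@@](C)(CCC=C(C)C)[C@H](C(C)=O)[C@@H](O[Si](C)(C)C(C)(C)C)CO[Si](C)(C)C(C)(C)C | intermediate
10 | side-chain glycol of 9 | C=C[C@@](C)(CCC(O)C(C)(C)O)[C@H](C(C)=O)[C@@H](O[Si](C)(C)C(C)(C)C)CO[Si](C)(C)C(C)(C)C | intermediate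
11 | C2 methyl ester glycol | COC(=O)[C@@](C)(CCC(O)C(C)(C)O)[C@H](C(C)=O)[C@@H](O[Si](C)(C)C(C)(C)C)CO[Si](C)(C)C(C)(C)C | intermediate
12 | keto aldehyde ester | COC(=O)[C@@](C)(CCC=O)[C@H](C(C)=O)[C@@H](O[Si](C)(C)C(C)(C)C)CO[Si](C)(C)C(C)(C)C | intermediate
13 | ketol ester (ring A closed, O11–H free) | COC(=O)[C@@]1(C)CCC(=O)[C@@](C)(O)[C@@H]1[C@@H](O[Si](C)(C)C(C)(C)C)CO[Si](C)(C)C(C)(C)C | intermediate
14 | keto lactone (6-oxabicyclo[3.2.1]octane-4,7-dione) | O=C1O[C@]2(C)C(=O)CC[C@@]1(C)[C@H]2[C@@H](O[Si](C)(C)C(C)(C)C)CO[Si](C)(C)C(C)(C)C | intermediate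
15 | bridged lactol carbinol | OC1O[C@]2(C)C(O)CC[C@@]1(C)[C@H]2[C@@H](O[Si](C)(C)C(C)(C)C)CO[Si](C)(C)C(C)(C)C | intermediate
16 | (E)-vinyl iodide 11,12-diol | I/C=C/[C@@]1(C)CCC(O)[C@@](C)(O)[C@@H]1[C@@H](O[Si](C)(C)C(C)(C)C)CO[Si](C)(C)C(C)(C)C | intermediate
17 | saturated ketol | I/C=C/[C@@]1(C)CCC(=O)[C@@](C)(O)[C@@H]1[C@@H](O[Si](C)(C)C(C)(C)C)CO[Si](C)(C)C(C)(C)C | intermediate
18 | α-hydroxy enone | I/C=C/[C@@]1(C)C=CC(=O)[C@@](C)(O)[C@@H]1[C@@H](O[Si](C)(C)C(C)(C)C)CO[Si](C)(C)C(C)(C)C | intermediate
19 | 11-acetate | I/C=C/[C@@]1(C)C=CC(=O)[C@@](C)(OC(C)=O)[C@@H]1[C@@H](O[Si](C)(C)C(C)(C)C)CO[Si](C)(C)C(C)(C)C | intermediate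
20 | primary C8 alcohol | I/C=C/[C@@]1(C)C=CC(=O)[C@@](C)(OC(C)=O)[C@@H]1[C@@H](O[Si](C)(C)C(C)(C)C)CO | intermediate
21 | C8 aldehyde | I/C=C/[C@@]1(C)C=CC(=O)[C@@](C)(OC(C)=O)[C@@H]1[C@@H](O[Si](C)(C)C(C)(C)C)C=O | intermediate
22 | bis-boron adduct (O8 diisopinocampheylborinate, C7 pinacol boronate) | I/C=C/[C@@]1(C)C=CC(=O)[C@@](C)(OC(C)=O)[C@@H]1[C@@H](O[Si](C)(C)C(C)(C)C)[C@@H](OB([C@@H]2C[C@@H]3C[C@H]([C@H]2C)C3(C)C)[C@@H]2C[C@@H]3C[C@H]([C@H]2C)C3(C)C)[C@@H](B2OC(C)(C)C(C)(C)O2)C=C | intermediate
23 | anti-7,8-diol | I/C=C/[C@@]1(C)C=CC(=O)[C@@](C)(OC(C)=O)[C@@H]1[C@@H](O[Si](C)(C)C(C)(C)C)[C@@H](O)[C@@H](O)C=C | intermediate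
24 | O7 2-bromopropanoate | I/C=C/[C@@]1(C)C=CC(=O)[C@@](C)(OC(C)=O)[C@@H]1[C@@H](O[Si](C)(C)C(C)(C)C)[C@@H](O)[C@@H](OC(=O)C(C)Br)C=C | intermediate
25 | α-acyloxy C8 ketone | I/C=C/[C@@]1(C)C=CC(=O)[C@@](C)(OC(C)=O)[C@@H]1[C@@H](O[Si](C)(C)C(C)(C)C)C(=O)[C@@H](OC(=O)C(C)Br)C=C | intermediate
26 | β-hydroxy-γ-lactone (ring C) | I/C=C/[C@@]1(C)C=CC(=O)[C@@](C)(OC(C)=O)[C@@H]1[C@@H](O[Si](C)(C)C(C)(C)C)[C@]2(O)[C@@H](C)C(=O)O[C@H]2C=C | intermediate
27 | (4S)-bis-allylic alcohol | C=C(C)[C@@H](O)/C=C/[C@@]1(C)C=CC(=O)[C@@](C)(OC(C)=O)[C@@H]1[C@@H](O[Si](C)(C)C(C)(C)C)[C@]2(O)[C@@H](C)C(=O)O[C@H]2C=C | intermediate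
28 | 4,8,9-triol | C=C(C)[C@@H](O)/C=C/[C@@]1(C)C=CC(=O)[C@@](C)(OC(C)=O)[C@@H]1[C@@H](O)[C@]2(O)[C@@H](C)C(=O)O[C@H]2C=C | intermediate
29 | 4,9,11-triacetate diene | C=C(C)[C@@H](OC(C)=O)/C=C/[C@@]1(C)C=CC(=O)[C@@](C)(OC(C)=O)[C@@H]1[C@@H](OC(C)=O)[C@]2(O)[C@@H](C)C(=O)O[C@H]2C=C | intermediate
30 | (2E,5Z)-macrocycle | CC(=O)O[C@H]1/C=C/[C@@]2(C)C=CC(=O)[C@@](C)(OC(C)=O)[C@@H]2[C@@H](OC(C)=O)[C@]2(O)[C@@H](C)C(=O)O[C@H]2/C=C1/C | intermediate
31 | allylic 6-hydroperoxide | C=C1[C@@H](OC(C)=O)/C=C/[C@@]2(C)C=CC(=O)[C@@](C)(OC(C)=O)[C@@H]2[C@@H](OC(C)=O)[C@]2(O)[C@@H](C)C(=O)O[C@H]2[C@@H]1OO | intermediate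
32 | 6-epi allylic alcohol | C=C1[C@@H](OC(C)=O)/C=C/[C@@]2(C)C=CC(=O)[C@@](C)(OC(C)=O)[C@@H]2[C@@H](OC(C)=O)[C@]2(O)[C@@H](C)C(=O)O[C@H]2[C@@H]1O | intermediate
33 | CNP0159278.2 | C=C1[C@@H](OC(C)=O)/C=C/[C@@]2(C)C=CC(=O)[C@@](C)(OC(C)=O)[C@@H]2[C@@H](OC(C)=O)[C@]2(O)[C@@H](C)C(=O)O[C@H]2[C@H]1Cl | target

Total step count: 26. Longest linear sequence: 26 steps (from 1 and 2).

Steps most likely to fail

Step 10. The closure may stall because the bulky C9 side chain has to become axial in the bicyclic product. Aldol closure of the aldehyde enolate onto C11, or slow epimerisation at C10, could also divert material. The fallback sets out from 12. Reductive carbonyl coupling with low-valent titanium (TiCl3(DME)1.5, Zn–Cu, DME, reflux; McMurry reaction) forms the same C11–C12 bond as an olefin, the cyclohexene ester F1. OsO4/NMO should attack the trisubstituted ring olefin from the face opposite the C9 side chain on C10 to give the cis-diol ester F2. Its O11 is cis to the ester and lactonises (DBU cat.) to the hydroxy lactone F3. Treatment with i-Bu2AlH as in step 11 brings the material back to the route at 15.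

Step 24. Ring closure to a strained ten-membered trisubstituted olefin may lose out to oligomerisation or catalyst decay. The fallback sets out from 26.
- Cross metathesis of the C7 vinyl group with methacrolein (second-generation Hoveyda–Grubbs catalyst, CH2Cl2, 40 °C) gives the (E)-enal F4.
- An intramolecular Nozaki–Hiyama–Kishi reaction (CrCl2, NiCl2 cat., DMSO–THF, high dilution) closes ring B at C3–C4 instead, giving the (5E)-macrocyclic alcohol F5, with C4 then under macrocyclic control.
- HF·pyridine gives the (5E)-triol F6, and Ac2O/pyridine gives the (5E)-triacetate F7.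
- The ene reaction of step 25 erases the olefin geometry and returns the material to the route at 32.

Step 26. The displacement may proceed with allylic transposition (SN2′ to the C16 chloride), or by ionisation with loss of configuration. The fallback sets out from 30 and makes the C–Cl bond while no allylic system is present. Dimethyldioxirane (acetone, 0 °C) should epoxidise the trisubstituted olefin on the outer face to give the 5,6-epoxide F8. Li2CuCl4 (THF) opens it at the secondary C6 with inversion to give the chlorohydrin F9. Dehydration of the tertiary C5 alcohol towards the C16 methyl with Burgess reagent (toluene, 50 °C) then returns to the route at 33.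

Further compounds
F1 | step 10 | cyclohexene ester (C11=C12) | COC(=O)[C@@]1(C)CCC=C(C)[C@@H]1[C@@H](O[Si](C)(C)C(C)(C)C)CO[Si](C)(C)C(C)(C)C
F2 | step 10 | cis-11,12-diol ester | COC(=O)[C@@]1(C)CC[C@@H](O)[C@@](C)(O)[C@@H]1[C@@H](O[Si](C)(C)C(C)(C)C)CO[Si](C)(C)C(C)(C)C
F3 | step 10 | 12-hydroxy lactone | O=C1O[C@]2(C)[C@H](O)CC[C@@]1(C)[C@H]2[C@@H](O[Si](C)(C)C(C)(C)C)CO[Si](C)(C)C(C)(C)C
F4 | step 24 | (E)-enal | I/C=C/[C@@]1(C)C=CC(=O)[C@@](C)(OC(C)=O)[C@@H]1[C@@H](O[Si](C)(C)C(C)(C)C)[C@]2(O)[C@@H](C)C(=O)O[C@H]2/C=C(\C)C=O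
F5 | step 24 | (5E)-macrocyclic alcohol | O[C@H]1/C=C/[C@@]2(C)C=CC(=O)[C@@](C)(OC(C)=O)[C@@H]2[C@@H](O[Si](C)(C)C(C)(C)C)[C@]2(O)[C@@H](C)C(=O)O[C@H]2/C=C1\C
F6 | step 24 | (5E)-triol | O[C@H]1/C=C/[C@@]2(C)C=CC(=O)[C@@](C)(OC(C)=O)[C@@H]2[C@@H](O)[C@]2(O)[C@@H](C)C(=O)O[C@H]2/C=C1\C
F7 | step 24 | (5E)-triacetate | CC(=O)O[C@H]1/C=C/[C@@]2(C)C=CC(=O)[C@@](C)(OC(C)=O)[C@@H]2[C@@H](OC(C)=O)[C@]2(O)[C@@H](C)C(=O)O[C@H]2/C=C1\C
F8 | step 26 | 5,6-epoxide | CC(=O)O[C@H]1/C=C/[C@@]2(C)C=CC(=O)[C@@](C)(OC(C)=O)[C@@H]2[C@@H](OC(C)=O)[C@]2(O)[C@@H](C)C(=O)O[C@H]2[C@@H]3O[C@]13C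
F9 | step 26 | 6-chloro-5-hydroxy chlorohydrin | C[C@@]1(O)[C@@H](OC(C)=O)/C=C/[C@@]2(C)C=CC(=O)[C@@](C)(OC(C)=O)[C@@H]2[C@@H](OC(C)=O)[C@]2(O)[C@@H](C)C(=O)O[C@H]2[C@H]1Cl
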